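The easiest thing to read from the earlier runs is the pace at which the solid substrate falls once it falls steadily.

common to all: gas 100 mM (held)

| charge | solid substrate | temperature | remark | time |
|---|---|---|---|---|
| south-east | 0.31 M | 55 °C | run made earlier |  |
| east | 0.48 M | 70 °C | run made earlier |  |
| Tuesday's | 0.22 M |  | at 60 °C throughout | 3.0 min |
| Saturday's | 0.22 M |  | at 80 °C until 3.0 min, from then on at 60 °C | 10 min |

- south-east (time / min: target / %, solid substrate / %): 3.00: 8.0, 63.0; 8.00: 26.7, 16.4; 15.0: 32.9, 0.1; 20.0: 33.1, 2.2; 30.0: 34.7, 0; 40.0: 32.3, 0.4
- east (time / min: target / %, solid substrate / %): 1.50: 5.7, 78.6; 2.50: 8.2, 70.5; 4.00: 12.4, 54.8; 6.00: 16.4, 33.7; 12.0: 19.4, 0; 20.0: 17.2, 0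

(readings scatter by 1 percentage point)

- given per volume of solution although it is solid: solid substrate
- at the start none of the solid substrate is in solution
- at the start none of the gas is in solution
- what has only dissolved of solid substrate counts as not reacted

- which of the two ends with the higher amount of target, in percent of the solid substrate charged ("neither" if they lie within 2 percentage points) (Tuesday's / Saturday's / neither)
- target at the end, in percent of the solid substrate charged, Tuesday's
- target at the end, in percent of the solid substrate charged, Saturday's

South-east loses 0.0932 /min of its charge between 3.00 min and 8.00 min, and east loses 0.105 /min between 2.50 min and 6.00 min. These fractions belong to different charges, so each must be multiplied by its charge before they can be compared. East's pace in substance then comes to 1.75 times south-east's, for the step from 55 °C to 70 °C.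

Suppose that pace does not depend on the charge, and that equal steps of temperature multiply it by equal factors. Tuesday's charge at 60 °C then needs 6.32 min. This is its clearing time, the charge divided by the steady pace. Stretched beyond the runs, the same reckoning gives 3.01 min at 80 °C.

Two chemists argue over this. The first holds a ceiling view: a flask ends at the plateau of its temperature, an overall selectivity, and the plateau read 33.1% in south-east, the cooler run with the smaller charge, against 19.4% in east. So the hot start should spoil Saturday's, and Tuesday's should win.

The second holds a clock view: Tuesday's stops at 0.474 of its clearing time, so it reaches about that fraction of south-east's plateau, 15.7%. By this reckoning Saturday's meets its clearing time at the change, so it should finish near east's plateau or above it, and Saturday's should win.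

The forecast takes the second side on the order, Saturday's, but its numbers are its own and differ from that reckoning: 10% for Tuesday's and 27% for Saturday's, with “the hot stage costing little”.

The flask gives Saturday's: Tuesday's 17.8%, Saturday's 32.3%.

    solid substrate ⇌ dissolved substrate, rate k1*(cs1 - [dissolved substrate]) while solid is left; crystals form when [dissolved substrate] > cs1 (solubility = 0.0700 M, k = 0.240 /s)
    dissolved substrate + reagent → target (k = 0.190 /M/s, Ea = 46.0 kJ/mol)
    dissolved substrate + target → side product (k = 0.160 /M/s, Ea = 57.0 kJ/mol)
    reagent → decomposition product (k = 3.60 × 10⁻⁵ /s, Ea = 110 kJ/mol)
    gas ⇌ reagent, rate k5*(csat - [reagent]) (kL = 0.0150 /s)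
    (constants at 80 °C)

Tuesday's, short of its clearing time, still holds 41.7% solid substrate at its end, while Saturday's holds 3.52% at its change. The time given is one part of the difference: Tuesday's held for 10 min reaches 38.0%, which is more than Saturday's 32.3%, and at equal time the ceiling view is right. Saturday's own figure is held down mainly by the conversion of dissolved substrate and target into side product, for without that step Saturday's reaches 94.0%. Tuesday's flask charged with 0.55 M has a clearing time of 15.8 min, so 3.0 min should leave 81.0% solid substrate; it holds 76.7%.

The numbers in the tables are calculated on assumed constants, and the scatter is random.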